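**Retrosynthetic overview**

1. Unit U is the 4-aryl-flavan-3-ol half (its C4 is bonded to C6 of the other half) and unit L is the flavan-3,4-diol half; flavan numbering (O1, C2, C3, C4, C4a, C8a; ring A benzo, ring B 2-aryl, ring C pyran) is used for both.
2. Target ⇐ global deprotection ⇐ hydroboration–oxidation of a 4-aryl-flav-3-ene of unit U (C2 controls C3 and C4) ⇐ dehydration of a 4-aryl-flavan-4-ol.
3. That carbinol ⇐ one-pot [3+3] annulation: an enantiopure O1–C2–C3 unit (C,O-dilithio derivative of a 2-bromo-1-arylethanol) adds through C3 to a 2-fluoro diaryl ketone (C4), then O1 displaces fluoride at C8a; ring C of unit U is the last ring formed.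
4. Enabling feature: in unit U, O1 sits on C8a of ring A, ortho to C4a, and C4 is the doubly benzylic carbon that carries ring A of both units. C4 and C8a can therefore be a non-enolizable ketone carbon and a C–F carbon with no ortho hydrogen, and C3 can be carried as CH2 so that only O1 can reach C8a.
5. The ketone ⇐ aryllithium from the 6-bromide of protected unit L + 3,4-bis(benzyloxy)-2-fluorobenzaldehyde. Unit L (ring C formed first, by the same annulation on that aldehyde with the enantiomeric bromohydrin) ⇐ flav-3-ene → 2,3-trans-3-ol → 3-one → 2,3-cis-3-ol → C4 oxidation and reduction to the all-cis 3,4-diol.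

Key step: step 16

Remark: a carbinol carbon that forms as an epimer mixture and is erased by a later step is drawn without a descriptor; 2-fluoro-3,4-dimethoxybenzaldehyde and 1-[4-(benzyloxy)phenyl]-2-bromoethan-1-one are taken as purchasable.

**Route**

Step 1
Reactants: 1 2-fluoro-3,4-dimethoxybenzaldehyde
Product: 2 2-fluoro-3,4-dihydroxybenzaldehyde
Conditions: BBr3 (3 equiv), CH2Cl2, −78 °C to rt; then H2O
Reagents that add atoms: none
Why: Lewis-acid cleavage of both aryl methyl ethers (BBr3 demethylation) should leave the aldehyde and the C–F bond untouched.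

Step 2
Reactants: 2 2-fluoro-3,4-dihydroxybenzaldehyde
Product: 3 3,4-bis(benzyloxy)-2-fluorobenzaldehyde
Conditions: BnBr (2.3 equiv), K2CO3, DMF, 60 °C
Reagents that add atoms: benzyl bromide, BrCc1ccccc1
Why: Williamson ether synthesis on both phenols; the benzyl ethers should survive every later base, hydride, borane and oxidant and leave only in step 19.

Step 3
Reactants: 4 1-[4-(benzyloxy)phenyl]-2-bromoethan-1-one
Product: 5 (R)-1-[4-(benzyloxy)phenyl]-2-bromoethan-1-ol
Conditions: (R)-2-methyl-CBS-oxazaborolidine (10 mol %), BH3·SMe2, THF, 0 °C; then MeOH, aqueous work-up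
Reagents that add atoms: none
Why: Corey–Bakshi–Shibata reduction; the (R)-catalyst should deliver hydride to the ketone face that gives the (R)-bromohydrin (aryl as the large group), and this carbon becomes C2 of unit L.

Step 4
Reactants: 5 (R)-1-[4-(benzyloxy)phenyl]-2-bromoethan-1-ol; 3 3,4-bis(benzyloxy)-2-fluorobenzaldehyde
Product: 8 (2S,4RS)-7,8-bis(benzyloxy)-2-[4-(benzyloxy)phenyl]chroman-4-ol, via β-oxido alkyllithium 6 (not isolated), via dilithium diolate 7 (not isolated)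
Conditions: 5, n-BuLi (1 equiv) then t-BuLi (2 equiv), Et2O–THF, −78 °C; 3, −78 °C; then KOt-Bu, DMF, 70 °C
Reagents that add atoms: none
Why: O-deprotonation and bromine–lithium exchange should give a β-oxido alkyllithium that adds to the aldehyde (1,2-addition), after which the benzylic alkoxide displaces the ortho fluoride (intramolecular SNAr, six-membered ring); C2 comes unchanged from 5 and both C4 epimers are used.

Step 5
Reactants: 8 (2S,4RS)-7,8-bis(benzyloxy)-2-[4-(benzyloxy)phenyl]chroman-4-ol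
Product: 9 (2S)-7,8-bis(benzyloxy)-2-[4-(benzyloxy)phenyl]-2H-chromene
Conditions: Burgess reagent, toluene, 60 °C
Reagents that add atoms: none
Why: Burgess dehydration (syn elimination of the C4 sulfamate with a C3 hydrogen) should give the flav-3-ene from both C4 epimers without acid, so the allylic, benzylic C2–O1 bond is not ionized.

Step 6
Reactants: 9 (2S)-7,8-bis(benzyloxy)-2-[4-(benzyloxy)phenyl]-2H-chromene
Product: 11 (2R,3S)-7,8-bis(benzyloxy)-2-[4-(benzyloxy)phenyl]chroman-3-ol, via C3 alkylborane 10 (not isolated)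
Conditions: BH3·THF, THF, 0 °C to rt; then aq. NaOH, H2O2, 0 °C
Reagents that add atoms: hydrogen peroxide, OO
Why: Brown hydroboration–oxidation; boron should add to C3 (away from the aryl-bearing C4) on the face anti to the C2 aryl group and is replaced by OH with retention, giving the 2,3-trans alcohol.

Step 7
Reactants: 11 (2R,3S)-7,8-bis(benzyloxy)-2-[4-(benzyloxy)phenyl]chroman-3-ol
Product: 12 (2R)-7,8-bis(benzyloxy)-2-[4-(benzyloxy)phenyl]chroman-3-one
Conditions: Dess–Martin periodinane, NaHCO3, CH2Cl2, 0 °C to rt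
Reagents that add atoms: none
Why: Dess–Martin oxidation under buffered, non-basic conditions should give the flavan-3-one without enolization at C2.

Step 8
Reactants: 12 (2R)-7,8-bis(benzyloxy)-2-[4-(benzyloxy)phenyl]chroman-3-one
Product: 13 (2R,3R)-7,8-bis(benzyloxy)-2-[4-(benzyloxy)phenyl]chroman-3-ol
Conditions: Li[HB(s-Bu)3], THF, −78 °C; then H2O
Reagents that add atoms: none
Why: the bulky hydride should attack the C3 ketone from the face opposite to the C2 aryl group (steric approach control), giving the 2,3-cis alcohol.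

Step 9
Reactants: 13 (2R,3R)-7,8-bis(benzyloxy)-2-[4-(benzyloxy)phenyl]chroman-3-ol
Product: 15 (2R,3S)-7,8-bis(benzyloxy)-2-[4-(benzyloxy)phenyl]-3-hydroxychroman-4-one, via 3,4-diol 14 (not isolated)
Conditions: DDQ (2.5 equiv), CH2Cl2–H2O (10:1), 0 °C to rt
Reagents that add atoms: water, O
Why: DDQ benzylic oxidation; hydride abstraction should occur at C4 (ortho to O1 and para to the C7 benzyloxy group), water traps the cation and a second DDQ oxidation of the electron-rich benzylic alcohol gives the aryl ketone, with C2 and C3 untouched.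

Step 10
Reactants: 15 (2R,3S)-7,8-bis(benzyloxy)-2-[4-(benzyloxy)phenyl]-3-hydroxychroman-4-one
Product: 16 (2R,3R,4R)-7,8-bis(benzyloxy)-2-[4-(benzyloxy)phenyl]chroman-3,4-diol
Conditions: NaBH4, MeOH–THF, −20 °C
Reagents that add atoms: none
Why: hydride reduction of the aryl ketone; attack anti to the axial C3 hydroxyl of the 2,3-cis series should give the 3,4-cis alcohol and so the all-cis triad of unit L.

Step 11
Reactants: 16 (2R,3R,4R)-7,8-bis(benzyloxy)-2-[4-(benzyloxy)phenyl]chroman-3,4-diol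
Product: 17 (2R,3S,4R)-7,8-bis(benzyloxy)-2-[4-(benzyloxy)phenyl]-3,4-bis[(tert-butyldimethylsilyl)oxy]chromane
Conditions: TBSOTf (2.5 equiv), 2,6-lutidine, CH2Cl2, 0 °C to rt
Reagents that add atoms: tert-butyldimethylsilyl trifluoromethanesulfonate, CC(C)(C)[Si](C)(C)OS(=O)(=O)C(F)(F)F
Why: silylation of both secondary alcohols; the silyl ethers should withstand aryllithium, alkoxide, borane and hydrogenolysis conditions and shield the benzylic C4–O bond.

Step 12
Reactants: 17 (2R,3S,4R)-7,8-bis(benzyloxy)-2-[4-(benzyloxy)phenyl]-3,4-bis[(tert-butyldimethylsilyl)oxy]chromane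
Product: 18 (2R,3S,4R)-7,8-bis(benzyloxy)-2-[4-(benzyloxy)phenyl]-6-bromo-3,4-bis[(tert-butyldimethylsilyl)oxy]chromane
Conditions: NBS, CH2Cl2–MeCN, 0 °C, dark
Reagents that add atoms: N-bromosuccinimide, O=C1CCC(=O)N1Br
Why: electrophilic aromatic bromination should go to C6, the only free ring A position that is ortho to the C7 benzyloxy group and para to O1.

Step 13
Reactants: 18 (2R,3S,4R)-7,8-bis(benzyloxy)-2-[4-(benzyloxy)phenyl]-6-bromo-3,4-bis[(tert-butyldimethylsilyl)oxy]chromane; 3 3,4-bis(benzyloxy)-2-fluorobenzaldehyde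
Product: 20 [3,4-bis(benzyloxy)-2-fluorophenyl]{(2R,3S,4R)-7,8-bis(benzyloxy)-2-[4-(benzyloxy)phenyl]-3,4-bis[(tert-butyldimethylsilyl)oxy]chroman-6-yl}methanol (carbinol epimers), via C6 aryllithium 19 (not isolated)
Conditions: n-BuLi, THF, −78 °C; then 3, −78 to −40 °C; then H2O
Reagents that add atoms: none
Why: bromine–lithium exchange and 1,2-addition of the aryllithium to the aldehyde should give the diarylmethanol; its carbinol center is not controlled and is erased in step 14.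

Step 14
Reactants: 20 the diarylmethanol of step 13
Product: 21 [3,4-bis(benzyloxy)-2-fluorophenyl]{(2R,3S,4R)-7,8-bis(benzyloxy)-2-[4-(benzyloxy)phenyl]-3,4-bis[(tert-butyldimethylsilyl)oxy]chroman-6-yl}methanone
Conditions: Dess–Martin periodinane, NaHCO3, CH2Cl2, rt
Reagents that add atoms: none
Why: Dess–Martin oxidation of the doubly benzylic alcohol should give the non-enolizable diaryl ketone, the C4/C8a dielectrophile of unit U.

Step 15
Reactants: 4 1-[4-(benzyloxy)phenyl]-2-bromoethan-1-one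
Product: 22 (S)-1-[4-(benzyloxy)phenyl]-2-bromoethan-1-ol
Conditions: (S)-2-methyl-CBS-oxazaborolidine (10 mol %), BH3·SMe2, THF, 0 °C; then MeOH, aqueous work-up
Reagents that add atoms: none
Why: Corey–Bakshi–Shibata reduction with the enantiomeric catalyst should give the (S)-bromohydrin, whose carbinol carbon becomes C2 of unit U.

Step 16
Reactants: 22 (S)-1-[4-(benzyloxy)phenyl]-2-bromoethan-1-ol; 21 the fluoro diaryl ketone of step 14
Product: 25 (2R,4RS)-7,8-bis(benzyloxy)-2-[4-(benzyloxy)phenyl]-4-{(2R,3S,4R)-7,8-bis(benzyloxy)-2-[4-(benzyloxy)phenyl]-3,4-bis[(tert-butyldimethylsilyl)oxy]chroman-6-yl}chroman-4-ol, via β-oxido alkyllithium 23 (not isolated), via dilithium diolate 24 (not isolated)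
Conditions: 22, n-BuLi (1 equiv) then t-BuLi (2 equiv), Et2O–THF, −78 °C; 21, −78 to −40 °C; then KOt-Bu, DMF, 70 °C
Reagents that add atoms: none
Why: O-deprotonation and bromine–lithium exchange convert 22 into the β-oxido alkyllithium 23, whose carbanion adds to the diaryl ketone of 21 (C3–C4), and after the change to the potassium alkoxide in DMF the benzylic alkoxide O1 attacks the fluorine-bearing C8a and expels fluoride through a Meisenheimer complex (O1–C8a). The closest known reactions are the addition of β-oxido organolithium compounds to ketones to give 1,3-diols and the alkoxide ring closure of 1-aryl-3-(2-fluoroaryl)propan-1-ols to flavans; step 4 runs the same pair of events on aldehyde 3. The one ring that closes, ring C of unit U, forms by a six-membered addition–elimination at the sp2 carbon C8a (formally 6-exo-trig). The only new stereocenter is the tertiary carbinol C4, which is not controlled and need not be because step 17 erases it, while C2 is brought in from 22 and is not touched. The step needs carbanion addition to outrun β-elimination of the organolithium and ring closure through O1 alone: the ketone has no α-hydrogen, C8a has no ortho hydrogen (no aryne), the C4 alkoxide could only close a four-membered ring, and C3 is carried as CH2 so that no second oxygen can reach C8a. In one operation the step joins the two flavan halves, closes the last ring and leaves a C4 oxygen from which steps 17 and 18 set C3 and C4.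

Step 17
Reactants: 25 the 4-aryl-flavan-4-ol of step 16
Product: 26 (2R)-7,8-bis(benzyloxy)-2-[4-(benzyloxy)phenyl]-4-{(2R,3S,4R)-7,8-bis(benzyloxy)-2-[4-(benzyloxy)phenyl]-3,4-bis[(tert-butyldimethylsilyl)oxy]chroman-6-yl}-2H-chromene
Conditions: Burgess reagent, THF, rt to 50 °C
Reagents that add atoms: none
Why: Burgess dehydration of the tertiary, doubly benzylic alcohol; both C4 epimers should converge on the single C3=C4 alkene because only C3 carries β-hydrogens, and the neutral conditions keep C2 intact.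

Step 18
Reactants: 26 the 4-aryl-flav-3-ene of step 17
Product: 28 (2S,3R,4R)-7,8-bis(benzyloxy)-2-[4-(benzyloxy)phenyl]-4-{(2R,3S,4R)-7,8-bis(benzyloxy)-2-[4-(benzyloxy)phenyl]-3,4-bis[(tert-butyldimethylsilyl)oxy]chroman-6-yl}chroman-3-ol (2,3-trans-3,4-trans), via C3 alkylborane 27 (not isolated)
Conditions: BH3·THF (excess), THF, 0 to 40 °C; then aq. NaOH, H2O2, 0 °C
Reagents that add atoms: hydrogen peroxide, OO
Why: Brown hydroboration–oxidation of the trisubstituted alkene; syn addition of H–B on the face anti to the C2 aryl group should put boron on C3 and hydrogen on C4, so that after oxidation with retention the C3 hydroxyl is trans to both the C2 aryl and the C4 aryl group.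

Step 19
Reactants: 28 the fully protected dimer of step 18
Product: 29 (2S,3R,4S)-4-{(2R,3S,4R)-3,4-bis[(tert-butyldimethylsilyl)oxy]-7,8-dihydroxy-2-(4-hydroxyphenyl)chroman-6-yl}-2-(4-hydroxyphenyl)chroman-3,7,8-triol
Conditions: H2 (1 atm), Pd(OH)2/C, EtOAc–THF, rt
Reagents that add atoms: none
Why: catalytic hydrogenolysis of the six aryl benzyl ethers; in a neutral, aprotic medium the flavan C–O and C–C bonds and the silyl-shielded benzylic C4–O bond of unit L should survive.

Step 20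
Reactants: 29 the bis-silyl ether of step 19
Product: 30 (2R,3R,4R)-2-(4-hydroxyphenyl)-6-[(2S,3R,4S)-3,7,8-trihydroxy-2-(4-hydroxyphenyl)chroman-4-yl]chroman-3,4,7,8-tetrol (target)
Conditions: HF·pyridine, excess pyridine, THF, 0 °C to rt
Reagents that add atoms: none
Why: fluoride-driven cleavage of both silyl ethers under buffered conditions should free the 3,4-diol without ionizing the benzylic C4–O bond.

**Compound list**

1 | 2-fluoro-3,4-dimethoxybenzaldehyde | O=Cc1ccc(OC)c(OC)c1F | starting material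
2 | 2-fluoro-3,4-dihydroxybenzaldehyde | O=Cc1ccc(O)c(O)c1F | intermediate
3 | 3,4-bis(benzyloxy)-2-fluorobenzaldehyde | O=Cc1ccc(OCc2ccccc2)c(OCc2ccccc2)c1F | intermediate
4 | 1-[4-(benzyloxy)phenyl]-2-bromoethan-1-one | O=C(CBr)c1ccc(OCc2ccccc2)cc1 | starting material
5 | (R)-1-[4-(benzyloxy)phenyl]-2-bromoethan-1-ol | O[C@@H](CBr)c1ccc(OCc2ccccc2)cc1 | intermediate
6 | lithium (1S)-1-[4-(benzyloxy)phenyl]-2-lithioethan-1-olate (same spatial arrangement as 5) | [Li]O[C@@H](C[Li])c1ccc(OCc2ccccc2)cc1 | intermediate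
7 | dilithium (1S,3RS)-1-[4-(benzyloxy)phenyl]-3-[3,4-bis(benzyloxy)-2-fluorophenyl]propane-1,3-bis(olate) | [Li]O[C@@H](CC(O[Li])c1ccc(OCc2ccccc2)c(OCc2ccccc2)c1F)c1ccc(OCc2ccccc2)cc1 | intermediate
8 | (2S,4RS)-7,8-bis(benzyloxy)-2-[4-(benzyloxy)phenyl]chroman-4-ol | c1ccccc1COc1ccc([C@H]2Oc3c(ccc(OCc4ccccc4)c3OCc3ccccc3)C(O)C2)cc1 | intermediate
9 | (2S)-7,8-bis(benzyloxy)-2-[4-(benzyloxy)phenyl]-2H-chromene | c1ccccc1COc1ccc([C@H]2Oc3c(ccc(OCc4ccccc4)c3OCc3ccccc3)C=C2)cc1 | intermediate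
10 | [(2S,3S)-7,8-bis(benzyloxy)-2-[4-(benzyloxy)phenyl]chroman-3-yl]borane (boron trans to the 2-aryl group) | c1ccccc1COc1ccc([C@H]2Oc3c(ccc(OCc4ccccc4)c3OCc3ccccc3)C[C@@H]2B)cc1 | intermediate
11 | (2R,3S)-7,8-bis(benzyloxy)-2-[4-(benzyloxy)phenyl]chroman-3-ol (2,3-trans) | c1ccccc1COc1ccc([C@H]2Oc3c(ccc(OCc4ccccc4)c3OCc3ccccc3)C[C@@H]2O)cc1 | intermediate
12 | (2R)-7,8-bis(benzyloxy)-2-[4-(benzyloxy)phenyl]chroman-3-one | c1ccccc1COc1ccc([C@H]2Oc3c(ccc(OCc4ccccc4)c3OCc3ccccc3)CC2=O)cc1 | intermediate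
13 | (2R,3R)-7,8-bis(benzyloxy)-2-[4-(benzyloxy)phenyl]chroman-3-ol (2,3-cis) | c1ccccc1COc1ccc([C@H]2Oc3c(ccc(OCc4ccccc4)c3OCc3ccccc3)C[C@H]2O)cc1 | intermediate
14 | (2R,3R,4RS)-7,8-bis(benzyloxy)-2-[4-(benzyloxy)phenyl]chroman-3,4-diol | c1ccccc1COc1ccc([C@H]2Oc3c(ccc(OCc4ccccc4)c3OCc3ccccc3)C(O)[C@H]2O)cc1 | intermediate
15 | (2R,3S)-7,8-bis(benzyloxy)-2-[4-(benzyloxy)phenyl]-3-hydroxychroman-4-one (2,3-cis) | c1ccccc1COc1ccc([C@H]2Oc3c(ccc(OCc4ccccc4)c3OCc3ccccc3)C(=O)[C@H]2O)cc1 | intermediate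
16 | (2R,3R,4R)-7,8-bis(benzyloxy)-2-[4-(benzyloxy)phenyl]chroman-3,4-diol (all-cis) | c1ccccc1COc1ccc([C@H]2Oc3c(ccc(OCc4ccccc4)c3OCc3ccccc3)[C@@H](O)[C@H]2O)cc1 | intermediate
17 | (2R,3S,4R)-7,8-bis(benzyloxy)-2-[4-(benzyloxy)phenyl]-3,4-bis[(tert-butyldimethylsilyl)oxy]chromane | c1ccccc1COc1ccc([C@H]2Oc3c(ccc(OCc4ccccc4)c3OCc3ccccc3)[C@@H](O[Si](C)(C)C(C)(C)C)[C@H]2O[Si](C)(C)C(C)(C)C)cc1 | intermediate
18 | (2R,3S,4R)-7,8-bis(benzyloxy)-2-[4-(benzyloxy)phenyl]-6-bromo-3,4-bis[(tert-butyldimethylsilyl)oxy]chromane | c1ccccc1COc1ccc([C@H]2Oc3c(cc(Br)c(OCc4ccccc4)c3OCc3ccccc3)[C@@H](O[Si](C)(C)C(C)(C)C)[C@H]2O[Si](C)(C)C(C)(C)C)cc1 | intermediate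
19 | 6-lithio analogue of 18 (lithium in place of bromine) | c1ccccc1COc1ccc([C@H]2Oc3c(cc([Li])c(OCc4ccccc4)c3OCc3ccccc3)[C@@H](O[Si](C)(C)C(C)(C)C)[C@H]2O[Si](C)(C)C(C)(C)C)cc1 | intermediate
20 | [3,4-bis(benzyloxy)-2-fluorophenyl]{(2R,3S,4R)-7,8-bis(benzyloxy)-2-[4-(benzyloxy)phenyl]-3,4-bis[(tert-butyldimethylsilyl)oxy]chroman-6-yl}methanol, carbinol epimers | c1ccccc1COc1ccc([C@H]2Oc3c(cc(C(O)c5ccc(OCc6ccccc6)c(OCc6ccccc6)c5F)c(OCc4ccccc4)c3OCc3ccccc3)[C@@H](O[Si](C)(C)C(C)(C)C)[C@H]2O[Si](C)(C)C(C)(C)C)cc1 | intermediate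
21 | [3,4-bis(benzyloxy)-2-fluorophenyl]{(2R,3S,4R)-7,8-bis(benzyloxy)-2-[4-(benzyloxy)phenyl]-3,4-bis[(tert-butyldimethylsilyl)oxy]chroman-6-yl}methanone | c1ccccc1COc1ccc([C@H]2Oc3c(cc(C(=O)c5ccc(OCc6ccccc6)c(OCc6ccccc6)c5F)c(OCc4ccccc4)c3OCc3ccccc3)[C@@H](O[Si](C)(C)C(C)(C)C)[C@H]2O[Si](C)(C)C(C)(C)C)cc1 | intermediate
22 | (S)-1-[4-(benzyloxy)phenyl]-2-bromoethan-1-ol | O[C@H](CBr)c1ccc(OCc2ccccc2)cc1 | intermediate
23 | lithium (1R)-1-[4-(benzyloxy)phenyl]-2-lithioethan-1-olate (same spatial arrangement as 22) | [Li]O[C@H](C[Li])c1ccc(OCc2ccccc2)cc1 | intermediate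
24 | dilithium salt of (1RS,3R)-1-[3,4-bis(benzyloxy)-2-fluorophenyl]-3-[4-(benzyloxy)phenyl]-1-{(2R,3S,4R)-7,8-bis(benzyloxy)-2-[4-(benzyloxy)phenyl]-3,4-bis[(tert-butyldimethylsilyl)oxy]chroman-6-yl}propane-1,3-diol | c1ccccc1COc1ccc([C@H]2Oc3c(cc(C(O[Li])(C[C@@H](O[Li])c7ccc(OCc8ccccc8)cc7)c5ccc(OCc6ccccc6)c(OCc6ccccc6)c5F)c(OCc4ccccc4)c3OCc3ccccc3)[C@@H](O[Si](C)(C)C(C)(C)C)[C@H]2O[Si](C)(C)C(C)(C)C)cc1 | intermediate
25 | (2R,4RS)-7,8-bis(benzyloxy)-2-[4-(benzyloxy)phenyl]-4-{(2R,3S,4R)-7,8-bis(benzyloxy)-2-[4-(benzyloxy)phenyl]-3,4-bis[(tert-butyldimethylsilyl)oxy]chroman-6-yl}chroman-4-ol | c1ccccc1COc1ccc([C@H]2Oc3c(cc(C5(O)C[C@H](c7ccc(OCc8ccccc8)cc7)Oc6c5ccc(OCc5ccccc5)c6OCc5ccccc5)c(OCc4ccccc4)c3OCc3ccccc3)[C@@H](O[Si](C)(C)C(C)(C)C)[C@H]2O[Si](C)(C)C(C)(C)C)cc1 | intermediate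
26 | (2R)-7,8-bis(benzyloxy)-2-[4-(benzyloxy)phenyl]-4-{(2R,3S,4R)-7,8-bis(benzyloxy)-2-[4-(benzyloxy)phenyl]-3,4-bis[(tert-butyldimethylsilyl)oxy]chroman-6-yl}-2H-chromene | c1ccccc1COc1ccc([C@H]2Oc3c(cc(C5=C[C@H](c7ccc(OCc8ccccc8)cc7)Oc6c5ccc(OCc5ccccc5)c6OCc5ccccc5)c(OCc4ccccc4)c3OCc3ccccc3)[C@@H](O[Si](C)(C)C(C)(C)C)[C@H]2O[Si](C)(C)C(C)(C)C)cc1 | intermediate
27 | C3 alkylborane of unit U: BH2 in place of the C3 hydroxyl of 28, trans to the C2 aryl and to the C4 aryl group | c1ccccc1COc1ccc([C@H]2Oc3c(cc([C@H]5c6ccc(OCc7ccccc7)c(OCc7ccccc7)c6O[C@@H](c6ccc(OCc7ccccc7)cc6)[C@@H]5B)c(OCc4ccccc4)c3OCc3ccccc3)[C@@H](O[Si](C)(C)C(C)(C)C)[C@H]2O[Si](C)(C)C(C)(C)C)cc1 | intermediate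
28 | (2S,3R,4R)-7,8-bis(benzyloxy)-2-[4-(benzyloxy)phenyl]-4-{(2R,3S,4R)-7,8-bis(benzyloxy)-2-[4-(benzyloxy)phenyl]-3,4-bis[(tert-butyldimethylsilyl)oxy]chroman-6-yl}chroman-3-ol (unit U 2,3-trans-3,4-trans) | c1ccccc1COc1ccc([C@H]2Oc3c(cc([C@H]5c6ccc(OCc7ccccc7)c(OCc7ccccc7)c6O[C@@H](c6ccc(OCc7ccccc7)cc6)[C@@H]5O)c(OCc4ccccc4)c3OCc3ccccc3)[C@@H](O[Si](C)(C)C(C)(C)C)[C@H]2O[Si](C)(C)C(C)(C)C)cc1 | intermediate
29 | (2S,3R,4S)-4-{(2R,3S,4R)-3,4-bis[(tert-butyldimethylsilyl)oxy]-7,8-dihydroxy-2-(4-hydroxyphenyl)chroman-6-yl}-2-(4-hydroxyphenyl)chroman-3,7,8-triol | Oc1ccc([C@H]2Oc3c(cc([C@H]5c6ccc(O)c(O)c6O[C@@H](c6ccc(O)cc6)[C@@H]5O)c(O)c3O)[C@@H](O[Si](C)(C)C(C)(C)C)[C@H]2O[Si](C)(C)C(C)(C)C)cc1 | intermediate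
30 | (2R,3R,4R)-2-(4-hydroxyphenyl)-6-[(2S,3R,4S)-3,7,8-trihydroxy-2-(4-hydroxyphenyl)chroman-4-yl]chroman-3,4,7,8-tetrol | Oc1ccc([C@H]2Oc3c(cc([C@H]4c5ccc(O)c(O)c5O[C@@H](c5ccc(O)cc5)[C@@H]4O)c(O)c3O)[C@@H](O)[C@H]2O)cc1 | target

**Step count and risks**

Total step count: 20. Longest linear sequence: 18 steps (steps 1, 2, 4 to 14 and 16 to 20; steps 3 and 15 are one-step side branches).

The three steps most likely to fail:

1. Step 16. β-Elimination or electron transfer from the alkyllithium may compete with addition to the hindered diaryl ketone. Fluoride displacement on the electron-rich ring (benzyloxy ortho to fluorine) may be slow enough that the silyl ethers erode on prolonged heating with alkoxide. Fallback: the annulation is run on the simple aldehyde and the halves are joined afterwards by aryl addition. It sets out from 22 and 3: under the conditions of step 4 they should give (2R,4RS)-7,8-bis(benzyloxy)-2-[4-(benzyloxy)phenyl]chroman-4-ol F1. Dess–Martin oxidation gives (2R)-7,8-bis(benzyloxy)-2-[4-(benzyloxy)phenyl]chroman-4-one F2. Aryllithium 19, transmetalated with CeCl3 to suppress enolization and ring opening of the flavanone, is then added to the C4 ketone of F2. The route is rejoined at 25.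

2. Step 9. Hydride abstraction may occur at C2 (a 4-alkoxybenzylic ether hydrogen) instead of C4, the dihydroflavonol may be dehydrogenated further, and the 2,3-cis α-hydroxy ketone may epimerize at C3. Fallback: a Woodward cis-hydroxylation that puts both oxygens on the hindered face. It sets out from 9: I2 and AgOAc in wet AcOH should first give the trans-iodo acetate (2R)-7,8-bis(benzyloxy)-2-[4-(benzyloxy)phenyl]-3-iodochroman-4-yl acetate F3 (iodine anti, acetoxy syn to the C2 aryl group). On heating, the acetate displaces iodide with inversion through a cis-fused acetoxonium ion, which water opens to the cis-hydroxy acetate (2R)-7,8-bis(benzyloxy)-2-[4-(benzyloxy)phenyl]-3-hydroxychroman-4-yl acetate F4 (both oxygens syn to the C2 aryl group; drawn as the 4-acetate, the 3-acetate converges as well). K2CO3 in MeOH removes the acetyl group. The route is rejoined at 16, so steps 6 to 10 are bypassed.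

3. Step 18. Addition of borane to the hindered, trisubstituted 1,1-diaryl alkene may be slow, may place boron at C4, or may occur syn to the C2 aryl group. Fallback: oxygen is brought in by epoxidation and the stereocenters are set under thermodynamic and hydride control. It sets out from 26: dimethyldioxirane in acetone should give the 3,4-epoxide F5 (oxygen anti to the C2 aryl group). BF3·OEt2 at −78 °C should trigger a Meinwald rearrangement (ionization at the doubly benzylic C4, hydride shift from C3) to the 4-aryl-flavan-3-one F6, whose C4 (doubly benzylic and α to the ketone) is equilibrated with Et3N to the 2,4-cis-diaryl isomer. NaBH4 (axial attack, equatorial alcohol) then gives the 2,3-trans-3,4-trans alcohol. The route is rejoined at 28.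

**Further compounds**

F1 | step 16 | (2R,4RS)-7,8-bis(benzyloxy)-2-[4-(benzyloxy)phenyl]chroman-4-ol | c1ccccc1COc1ccc([C@@H]2Oc3c(ccc(OCc4ccccc4)c3OCc3ccccc3)C(O)C2)cc1
F2 | step 16 | (2R)-7,8-bis(benzyloxy)-2-[4-(benzyloxy)phenyl]chroman-4-one | c1ccccc1COc1ccc([C@@H]2Oc3c(ccc(OCc4ccccc4)c3OCc3ccccc3)C(=O)C2)cc1
F3 | step 9 | (2R)-7,8-bis(benzyloxy)-2-[4-(benzyloxy)phenyl]-3-iodochroman-4-yl acetate, iodine trans and acetoxy cis to the 2-aryl group | c1ccccc1COc1ccc([C@H]2Oc3c(ccc(OCc4ccccc4)c3OCc3ccccc3)[C@@H](OC(C)=O)[C@@H]2I)cc1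
F4 | step 9 | (2R)-7,8-bis(benzyloxy)-2-[4-(benzyloxy)phenyl]-3-hydroxychroman-4-yl acetate, hydroxyl and acetoxy both cis to the 2-aryl group | c1ccccc1COc1ccc([C@H]2Oc3c(ccc(OCc4ccccc4)c3OCc3ccccc3)[C@@H](OC(C)=O)[C@H]2O)cc1
F5 | step 18 | 3,4-epoxide of 26, epoxide oxygen trans to the 2-aryl group of unit U | c1ccccc1COc1ccc([C@H]2Oc3c(cc([C@@]56c7ccc(OCc8ccccc8)c(OCc8ccccc8)c7O[C@@H](c7ccc(OCc8ccccc8)cc7)[C@@H]5O6)c(OCc4ccccc4)c3OCc3ccccc3)[C@@H](O[Si](C)(C)C(C)(C)C)[C@H]2O[Si](C)(C)C(C)(C)C)cc1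
F6 | step 18 | 3-ketone of unit U corresponding to 28 (C3 carbonyl, 2-aryl and 4-aryl groups cis) | c1ccccc1COc1ccc([C@H]2Oc3c(cc([C@H]5c6ccc(OCc7ccccc7)c(OCc7ccccc7)c6O[C@@H](c6ccc(OCc7ccccc7)cc6)C5=O)c(OCc4ccccc4)c3OCc3ccccc3)[C@@H](O[Si](C)(C)C(C)(C)C)[C@H]2O[Si](C)(C)C(C)(C)C)cc1
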